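**Read slopes.** The rate constants I could read were pseudo-first-order slopes of ln(left-handed substrate) against time: 0.185 /min on Thursday and 0.211 /min on Sunday, with 1 equiv and 4 equiv of solid reagent. Friday's, at 20 mol% of free catalyst, read 0.487 /min, which is 2.46 times their mean.

| flask | left-handed substrate | right-handed substrate | solid reagent | free catalyst | impurity | remark |
|---|---|---|---|---|---|---|
| Thursday's | 0.20 M | 0.20 M | 1 equiv | 10 mol% | 5.9 mM | run made earlier |
| Sunday's | 0.20 M | 0.20 M | 4 equiv | 10 mol% | 5.9 mM | run made earlier |
| Friday's | 0.20 M | 0.20 M | 2 equiv | 20 mol% | 5.9 mM | run made earlier |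
| flask | 0.20 M | 0.20 M | 2.00 equiv | 10 mol% | 5.9 mM |  |

| run | time / min | left-handed product / % | left-handed substrate / % |
|---|---|---|---|
| Thursday's | 0.417 | 3.3 | 46.6 |
| Thursday's | 0.833 | 7.9 | 42.5 |
| Thursday's | 1.33 | 11.0 | 39.0 |
| Thursday's | 1.50 | 13.0 | 36.8 |
| Thursday's | 2.00 | 16.5 | 34.4 |
| Thursday's | 2.50 | 18.3 | 31.7 |
| Sunday's | 0.417 | 3.7 | 46.9 |
| Sunday's | 0.833 | 7.2 | 42.5 |
| Sunday's | 1.33 | 11.4 | 38.5 |
| Sunday's | 1.50 | 14.0 | 36.9 |
| Sunday's | 2.00 | 16.8 | 33.7 |
| Sunday's | 2.50 | 19.7 | 30.2 |
| Friday's | 0.200 | 3.2 | 47.5 |
| Friday's | 0.667 | 13.1 | 38.0 |
| Friday's | 1.00 | 18.2 | 32.4 |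
| Friday's | 1.50 | 25.2 | 24.3 |
| Friday's | 2.50 | 34.8 | 15.5 |

(standard deviation of a reading: 0.5 percentage points)

- free catalyst is single-handed; left-handed substrate and right-handed substrate are mirror images of each other, charged as a racemate, each of them at the stated concentration
- solid, in amounts per volume of the solution: solid reagent
- the numbers in the tables scatter with a standard deviation of 0.5 percentage points
- at the start none of the solid reagent is in solution

1. apparent order in free catalyst when 30% of the left-handed substrate and right-handed substrate together are converted (percent change of the rate of making left-handed product for one percent more free catalyst charged)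
2. factor on the rate of making left-handed product when 30% of the left-handed substrate and right-handed substrate together are converted if free catalyst is charged twice over

**Bench note.** A gain beyond proportion suggested that a fixed amount of catalyst was being lost, so I took the impurity to kill it one for one. This flask then holds 14.1 mM: the live catalyst, charged free catalyst minus charged impurity. That is 70.5% of the charge, and I expected [free catalyst] to stand there at 30% conversion. The order is charge over live catalyst, 1.42, and doubling gives 2.42.

**The forecast.** The forecast, citing “the impurity titrating catalyst”, gave 1.42 (1.2 to 1.6) and 2.42 (2.2 to 2.65).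

**The flask.** It gave an order of 1.4 and a factor of 2.35.

    coupling partner + free catalyst + left-handed substrate → free catalyst + left-handed product (k = 1.70 /M²/s)
    coupling partner + free catalyst + right-handed substrate → free catalyst + right-handed product (k = 0.700 /M²/s)
    free catalyst + impurity → spent catalyst (k = 200 /M/s)
    solid reagent ⇌ coupling partner, rate k4*(cs4 - [coupling partner]) while solid is left; crystals form when [coupling partner] > cs4 (solubility = 0.150 M, k = 0.210 /s)

**What happened.** By 0.300 min this flask's impurity stood at 0%, with free catalyst at 70.5% and spent catalyst at 29.5%. Both couplings then ran on that free catalyst, with [coupling partner] at 0.147 M and solid reagent at 29.1% at 3.00 min. Friday's charge holds 34.1 mM of live catalyst, and twice the free catalyst gave a rate factor of 2.35.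

(The readings come from a simulation with made-up constants, and the scatter is random.)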